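**Retrosynthetic overview**
1. The target 14 comes from the (S)-dibenzyl flavanone 13 by neutral hydrogenolysis; 13 comes from racemic flavanone 12 by a transfer-hydrogenation kinetic resolution (maximum 50 % yield).
2. Ring C is closed last, by intramolecular oxa-Michael addition of the 2'-hydroxychalcone 11.
3. The key C–C bond is made by an intermolecular Claisen–Schmidt aldol condensation of ring-A acetophenone 6 with ring-B aldehyde 9.
4. 6 comes from 3,4,5-trimethoxyphenol (C-acetylation, bromination, Cu-catalysed methoxylation, chelation-controlled demethylation, monobenzylation); 9 comes from 2,6-dimethoxybenzaldehyde.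
5. Rings A and B are bought as benzenes; only ring C is built.

Assumption: simple reagents (AcOH, NBS, NaOMe, BCl3, BnBr, H2 and the like) are not numbered; only compounds that carry part of the target skeleton are.

**Route**

Step 1
Reactants: 1 3,4,5-trimethoxyphenol
Product: 2 1-(6-hydroxy-2,3,4-trimethoxyphenyl)ethan-1-one
Conditions: AcOH, BF3·OEt2 (3 equiv), 90 °C, 3 h; then H2O
Reagents that add atoms: acetic acid, CC(=O)O
Why: BF3-promoted Friedel–Crafts C-acylation goes to one of the two equivalent positions ortho to the phenol, and the resulting chelated ortho-hydroxy ketone resists a second acylation.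

Step 2
Reactants: 2 1-(6-hydroxy-2,3,4-trimethoxyphenyl)ethan-1-one
Product: 3 1-(3-bromo-2-hydroxy-4,5,6-trimethoxyphenyl)ethan-1-one
Conditions: NBS (1.05 equiv), MeCN, 0 °C → rt
Reagents that add atoms: N-bromosuccinimide, O=C1CCC(=O)N1Br
Why: Electrophilic aromatic bromination takes the single remaining ring C–H, which is ortho to the free phenol and far more reactive than the acetyl methyl group.

Step 3
Reactants: 3 1-(3-bromo-2-hydroxy-4,5,6-trimethoxyphenyl)ethan-1-one
Product: 4 1-(2-hydroxy-3,4,5,6-tetramethoxyphenyl)ethan-1-one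
Conditions: NaOMe (6 equiv), CuBr (20 mol%), DMF/MeOH, 110 °C; then aq. HCl
Reagents that add atoms: sodium methoxide, [Na+].[O-]C
Why: Ullmann-type copper-catalysed methoxylation of an ortho-bromophenol, the reaction type that converts 5-bromovanillin into syringaldehyde, replaces Br by OMe and tolerates the phenoxide and the ketone.

Step 4
Reactants: 4 1-(2-hydroxy-3,4,5,6-tetramethoxyphenyl)ethan-1-one
Product: 5 1-(2,6-dihydroxy-3,4,5-trimethoxyphenyl)ethan-1-one
Conditions: BCl3 (2.2 equiv), CH2Cl2, –78 → 0 °C; then H2O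
Reagents that add atoms: none
Why: Chelation-controlled Lewis-acid ether cleavage removes only the methyl ether ortho to the carbonyl, so the three contiguous methoxy groups survive at low temperature.

Step 5
Reactants: 5 1-(2,6-dihydroxy-3,4,5-trimethoxyphenyl)ethan-1-one
Product: 6 1-[2-(benzyloxy)-6-hydroxy-3,4,5-trimethoxyphenyl]ethan-1-one
Conditions: BnBr (1.05 equiv), K2CO3 (1.1 equiv), acetone, reflux
Reagents that add atoms: benzyl bromide, BrCc1ccccc1
Why: Williamson ether synthesis on a symmetric diol stops at the mono-ether because the remaining hydroxyl is held in a strong hydrogen bond to the ketone and is much less nucleophilic.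

Step 6
Reactants: 7 2,6-dimethoxybenzaldehyde
Product: 8 2-hydroxy-6-methoxybenzaldehyde
Conditions: BCl3 (1.2 equiv), CH2Cl2, –78 → 0 °C; then H2O
Reagents that add atoms: none
Why: Chelation-controlled demethylation ortho to the aldehyde stops after one ether because the aryloxyboron chelate formed deactivates the carbonyl towards a second BCl3.

Step 7
Reactants: 8 2-hydroxy-6-methoxybenzaldehyde
Product: 9 2-(benzyloxy)-6-methoxybenzaldehyde
Conditions: BnBr (1.1 equiv), K2CO3, DMF, rt
Reagents that add atoms: benzyl bromide, BrCc1ccccc1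
Why: Williamson ether synthesis on the only phenol present; the non-enolisable aldehyde is inert to K2CO3.

Step 8
Reactants: 6 1-[2-(benzyloxy)-6-hydroxy-3,4,5-trimethoxyphenyl]ethan-1-one; 9 2-(benzyloxy)-6-methoxybenzaldehyde
Product: 11 (E)-1-[2-(benzyloxy)-6-hydroxy-3,4,5-trimethoxyphenyl]-3-[2-(benzyloxy)-6-methoxyphenyl]prop-2-en-1-one, via β-hydroxy ketone 10 (not isolated)
Conditions: KOH (50 % aq., excess), EtOH, rt, 48 h; then aq. HCl to pH 5
Reagents that add atoms: none
Why: Claisen–Schmidt aldol condensation: the enolate of methyl ketone 6 adds to the non-enolisable aldehyde 9 and the aldol 10 loses water by E1cB to give the conjugated (E)-enone; benzyl ethers are stable to hydroxide.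

Step 9
Reactants: 11 (E)-1-[2-(benzyloxy)-6-hydroxy-3,4,5-trimethoxyphenyl]-3-[2-(benzyloxy)-6-methoxyphenyl]prop-2-en-1-one
Product: 12 rac-5-(benzyloxy)-2-[2-(benzyloxy)-6-methoxyphenyl]-6,7,8-trimethoxy-2,3-dihydro-4H-chromen-4-one
Conditions: NaOAc (5 equiv), EtOH, reflux, 24–48 h
Reagents that add atoms: none
Why: Base-mediated 6-endo intramolecular oxa-Michael addition; the two ortho substituents on ring A twist the enone out of conjugation so the equilibrium favours the flavanone, and C2 is formed racemic.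

Step 10
Reactants: 12 rac-5-(benzyloxy)-2-[2-(benzyloxy)-6-methoxyphenyl]-6,7,8-trimethoxy-2,3-dihydro-4H-chromen-4-one
Product: 13 (2S)-5-(benzyloxy)-2-[2-(benzyloxy)-6-methoxyphenyl]-6,7,8-trimethoxy-2,3-dihydro-4H-chromen-4-one
Conditions: RuCl[(R,R)-TsDPEN](p-cymene) (2 mol%), HCO2H/Et3N (5:2), EtOAc, 40 °C, stopped at about 55 % conversion; chromatography
Reagents that add atoms: none
Why: Noyori–Ikariya asymmetric transfer hydrogenation used as a kinetic resolution: the (R,R) catalyst forms the (4R) alcohol and is matched only for (2R)-12 (cis product), so the (2S) ketone is left behind in high ee at no more than 50 % yield.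

Step 11
Reactants: 13 (2S)-5-(benzyloxy)-2-[2-(benzyloxy)-6-methoxyphenyl]-6,7,8-trimethoxy-2,3-dihydro-4H-chromen-4-one
Product: 14 (2S)-5-hydroxy-2-(2-hydroxy-6-methoxyphenyl)-6,7,8-trimethoxy-2,3-dihydro-4H-chromen-4-one
Conditions: H2 (1 atm), 10 % Pd/C, EtOAc, rt; filter, chromatograph without base
Reagents that add atoms: none
Why: Heterogeneous hydrogenolysis cleaves the two primary benzyl aryl ethers under neutral conditions, so C2, which would racemise by base-induced retro-oxa-Michael opening, keeps its (S) configuration.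

**Compound list**

1 | 3,4,5-trimethoxyphenol | COc1cc(O)cc(OC)c1OC | starting material
2 | 1-(6-hydroxy-2,3,4-trimethoxyphenyl)ethan-1-one | CC(=O)c1c(O)cc(OC)c(OC)c1OC | intermediate
3 | 1-(3-bromo-2-hydroxy-4,5,6-trimethoxyphenyl)ethan-1-one | CC(=O)c1c(O)c(Br)c(OC)c(OC)c1OC | intermediate
4 | 1-(2-hydroxy-3,4,5,6-tetramethoxyphenyl)ethan-1-one | CC(=O)c1c(O)c(OC)c(OC)c(OC)c1OC | intermediate
5 | 1-(2,6-dihydroxy-3,4,5-trimethoxyphenyl)ethan-1-one | CC(=O)c1c(O)c(OC)c(OC)c(OC)c1O | intermediate
6 | 1-[2-(benzyloxy)-6-hydroxy-3,4,5-trimethoxyphenyl]ethan-1-one | CC(=O)c1c(O)c(OC)c(OC)c(OC)c1OCc1ccccc1 | intermediate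
7 | 2,6-dimethoxybenzaldehyde | COc1cccc(OC)c1C=O | starting material
8 | 2-hydroxy-6-methoxybenzaldehyde | COc1cccc(O)c1C=O | intermediate
9 | 2-(benzyloxy)-6-methoxybenzaldehyde | COc1cccc(OCc2ccccc2)c1C=O | intermediate
10 | rac-1-[2-(benzyloxy)-6-hydroxy-3,4,5-trimethoxyphenyl]-3-[2-(benzyloxy)-6-methoxyphenyl]-3-hydroxypropan-1-one (aldol adduct, not isolated) | COc1cccc(OCc2ccccc2)c1C(O)CC(=O)c1c(O)c(OC)c(OC)c(OC)c1OCc1ccccc1 | intermediate
11 | (E)-1-[2-(benzyloxy)-6-hydroxy-3,4,5-trimethoxyphenyl]-3-[2-(benzyloxy)-6-methoxyphenyl]prop-2-en-1-one | COc1cccc(OCc2ccccc2)c1/C=C/C(=O)c1c(O)c(OC)c(OC)c(OC)c1OCc1ccccc1 | intermediate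
12 | rac-5-(benzyloxy)-2-[2-(benzyloxy)-6-methoxyphenyl]-6,7,8-trimethoxy-2,3-dihydro-4H-chromen-4-one (racemate) | COc1cccc(OCc2ccccc2)c1C1CC(=O)c2c(OCc3ccccc3)c(OC)c(OC)c(OC)c2O1 | intermediate
13 | (2S)-5-(benzyloxy)-2-[2-(benzyloxy)-6-methoxyphenyl]-6,7,8-trimethoxy-2,3-dihydro-4H-chromen-4-one | COc1cccc(OCc2ccccc2)c1[C@@H]1CC(=O)c2c(OCc3ccccc3)c(OC)c(OC)c(OC)c2O1 | intermediate
14 | (2S)-5-hydroxy-2-(2-hydroxy-6-methoxyphenyl)-6,7,8-trimethoxy-2,3-dihydro-4H-chromen-4-one | COc1cccc(O)c1[C@@H]1CC(=O)c2c(O)c(OC)c(OC)c(OC)c2O1 | target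

**Summary**

Total step count: 11. Longest linear sequence: 9 steps (steps 1–5, then 8–11); the ring-B branch is steps 6–7.

**Steps most likely to fail, and fallbacks**

Step 10 (kinetic resolution). The ketone is electron-rich and flanked by the 5-benzyloxy group, so transfer hydrogenation may be slow or poorly selective. The fallback sets out from 12 and comes back at 13. NaBH4 (MeOH/THF, 0 °C) reduces 12 to the racemic cis alcohol rac-(2S,4S)-5-(benzyloxy)-2-[2-(benzyloxy)-6-methoxyphenyl]-6,7,8-trimethoxy-3,4-dihydro-2H-chromen-4-ol F1. Lipase-catalysed acylation (Candida antarctica lipase B, vinyl acetate, MTBE, 40 °C, about 50 % conversion) acetylates the (4R) alcohol and leaves (2S,4S)-5-(benzyloxy)-2-[2-(benzyloxy)-6-methoxyphenyl]-6,7,8-trimethoxy-3,4-dihydro-2H-chromen-4-ol F2. After chromatographic separation from the acetate, F2 is oxidised with Dess–Martin periodinane (CH2Cl2, rt) to 13; C2 is untouched throughout.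

Step 3 (copper-catalysed methoxylation). The bromide is flanked by a phenoxide and a methoxy group, so protodebromination back to 2 or low conversion is possible. The fallback sets out from 2 and comes back at 4, bypassing steps 2 and 3. Duff formylation (hexamethylenetetramine, CF3CO2H, 80 °C; then aq. HCl) at the one free ring position gives 3-acetyl-2-hydroxy-4,5,6-trimethoxybenzaldehyde F3. Dakin oxidation (H2O2, aq. NaOH, 0 °C → rt) gives 1-(2,3-dihydroxy-4,5,6-trimethoxyphenyl)ethan-1-one F4. Selective methylation of the non-chelated 3-hydroxyl through the dianion (NaH 2.1 equiv, DMSO; then MeI 1.0 equiv) gives 4.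

Step 9 (ring closure of the chalcone). The oxa-Michael addition is an equilibrium and the β-carbon carries a di-ortho-substituted, electron-rich aryl group, so conversion may stall. The fallback sets out from 6 and 9 and comes back at 12. The aldol is run as a kinetic addition (LiN(SiMe3)2 2.2 equiv, THF, –78 °C; then 9; NH4Cl quench) so that the β-hydroxy ketone 10 is isolated instead of dehydrated. Ring C is then closed irreversibly by an intramolecular Mitsunobu etherification (PPh3, DIAD, THF, 0 °C), in which the ring-A phenol displaces the activated carbinol to give 12. Stereochemical leakage does not matter here because 12 is racemic.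

**Further compounds**

F1 | step 10 | rac-(2S,4S)-5-(benzyloxy)-2-[2-(benzyloxy)-6-methoxyphenyl]-6,7,8-trimethoxy-3,4-dihydro-2H-chromen-4-ol (cis, racemic; one enantiomer drawn) | COc1cccc(OCc2ccccc2)c1[C@@H]1C[C@H](O)c2c(OCc3ccccc3)c(OC)c(OC)c(OC)c2O1
F2 | step 10 | (2S,4S)-5-(benzyloxy)-2-[2-(benzyloxy)-6-methoxyphenyl]-6,7,8-trimethoxy-3,4-dihydro-2H-chromen-4-ol | COc1cccc(OCc2ccccc2)c1[C@@H]1C[C@H](O)c2c(OCc3ccccc3)c(OC)c(OC)c(OC)c2O1
F3 | step 3 | 3-acetyl-2-hydroxy-4,5,6-trimethoxybenzaldehyde | CC(=O)c1c(O)c(C=O)c(OC)c(OC)c1OC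
F4 | step 3 | 1-(2,3-dihydroxy-4,5,6-trimethoxyphenyl)ethan-1-one | CC(=O)c1c(O)c(O)c(OC)c(OC)c1OC
F0 | step 9 | none | none
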